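The capture agent is what differs between the two earlier runs, maple and birch. In both, the solid substrate dissolves to starting material, which goes on with reagent to target or to side product.

| setting | maple | birch | flask |
|---|---|---|---|
| solid substrate | 0.19 M | 0.19 M | 0.19 M |
| reagent | 2.5 equiv | 2.5 equiv | 2.50 equiv |
| capture agent | 4.8 mM | 19 mM | 9.50 mM |
| remark | run made earlier | run made earlier |  |
| time |  |  | 10 h |

| run | time / h | target / % | side product / % |
|---|---|---|---|
| maple | 0.417 | 19.1 | 15.8 |
| maple | 1.33 | 46.5 | 39.0 |
| maple | 2.50 | 52.1 | 43.7 |
| maple | 3.00 | 52.4 | 44.7 |
| maple | 5.00 | 53.0 | 45.4 |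
| maple | 6.00 | 54.1 | 46.5 |
| maple | 8.00 | 54.4 | 45.7 |
| birch | 0.667 | 31.9 | 28.3 |
| birch | 1.00 | 39.5 | 37.5 |
| birch | 1.33 | 45.3 | 39.9 |
| birch | 2.50 | 50.2 | 43.3 |
| birch | 3.00 | 53.3 | 45.3 |
| birch | 5.00 | 53.1 | 43.9 |
| birch | 8.00 | 52.2 | 44.6 |

(standard deviation of a reading: 1 percentage point)

- solid, in amounts per volume of the solution: solid substrate
- candidate steps: starting material <-> intermediate B; starting material + reagent <-> intermediate A; starting material + reagent -> intermediate C; reagent + intermediate B <-> intermediate D; intermediate A -> side product; capture agent + intermediate B -> trapped intermediate; solid substrate <-> starting material; reagent + intermediate C -> target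
- at the start none of the solid substrate is in solution

- share of target in target plus side product at 8.0 min
- share of target in target plus side product at 10 h

I take target over target plus side product in the last reading of each run, 54.3% for maple and 53.9% for birch. Their mean, 54.1%, I call the late share.

Two things look at odds here. Birch holds 3.96 times the capture agent of maple, and its last total of target plus side product is lower, 96.8% against 100%. Yet the two shares differ by 0.40 percentage points, less than the 1 point scatter of one reading.

The candidate steps clear this up as I read them. The capture agent takes intermediate B, which forms from starting material, and starting material also feeds both branches, so I expect what it traps to be lost to target and side product alike: at this reagent charge, the late readings of birch show a lower total than those of maple and nearly the same share. For this flask, at 9.50 mM, I therefore expect the late share again at 10 h.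

The forecast gives 53% at 8.0 min and 54.2% at 10 h, holding that “their ratio stays constant even as the solid dissolves”.

The flask gives 56.3% at 8.0 min and 54.0% at 10 h, so the early share stands 2.3 points above the late one.

    starting material ⇌ intermediate B (K = 0.540, k = 0.0180 s⁻¹)
    starting material + reagent ⇌ intermediate A (K = 6.40 M⁻¹, k = 0.00160 M⁻¹ s⁻¹)
    starting material + reagent → intermediate C (k = 0.00170 M⁻¹ s⁻¹)
    reagent + intermediate B ⇌ intermediate D (K = 0.680 M⁻¹, k = 0.0210 M⁻¹ s⁻¹)
    intermediate A → side product (k = 0.00240 s⁻¹)
    capture agent + intermediate B → trapped intermediate (k = 0.00390 M⁻¹ s⁻¹)
    solid substrate ⇌ starting material, rate k7*(cs7 - [starting material]) while solid is left; crystals form when [starting material] > cs7 (solubility = 0.110 M, k = 0.00250 s⁻¹)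
    reagent + intermediate C → target (k = 0.00670 M⁻¹ s⁻¹)

At 10.0 h the flask holds 53.1% target and 45.3% side product, with 0% of the solid substrate, the limiting reagent, 0% of starting material, and 39% of the reagent's own charge left. The late share on that total gives 53.2% target. The neighbour flask with 1.50 equiv of reagent holds 42.8% side product at 10.0 h, and there the late share gives 49.9% target against the 49.4% it holds.

Readings and results were computed on assumed constants; scatter was added.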